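(All runs were computed on assumed constants; the scatter is artificial.)

**The decision.** At 20 min the violet flask offers four moves, and the reckoning follows one number: how much target each coupling partner gives before it is lost.

all flasks: substrate 0.36 M; initiator 0.64 mol%; radical scavenger 0.02 mol%

| run | coupling partner | temperature | remark | time |
|---|---|---|---|---|
| violet | 0.95 equiv | 40 °C | the very flask that is asked about, followed so far |  |
| ochre | 0.95 equiv | 46 °C | run made earlier |  |
| flask | 0.950 equiv | 40 °C |  | 20 min |

- violet (time / min: target / %): 1.00: 14.0; 3.00: 23.5; 6.00: 24.8; 8.00: 24.1; 12.0: 24.8; 15.0: 25.6; 20.0: 23.3
- ochre (time / min: target / %): 1.00: 16.0; 3.00: 20.2; 6.00: 20.2; 8.00: 19.7; 12.0: 20.7; 15.0: 20.2; 20.0: 19.4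

(standard deviation of a reading: 0.5 percentage points)

- in percentages every species weighs as the substrate in it: one ended chains A counts as two
- target that was removed still counts
- reactions considered so far: chain carrier + radical scavenger -> ended chains B; coupling partner -> decomposed reagent; initiator -> 2 initiating radical; coupling partner + chain carrier -> target + initiating radical; substrate + initiating radical -> chain carrier; 2 chain carrier -> ended chains A
- additions bring no volume worth counting

- larch: at 20 min add coupling partner, 50.0% of the amount charged, then wait 6.0 min
- elm: at 20 min take out 90% of the target then present, then wait 6.0 min
- cedar: at 20 min raise the temperature by 25 K, then wait 6.0 min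
- maple: change nothing and wait 6.0 min more

- target, in percent of the substrate first charged, at 20 min
- which option adds most target ("none" when 2 percentage points or less is all one gets) (larch / elm / cedar / maple / none)
- target present, with what was taken out counted in, in percent of the substrate first charged, after larch
- target present, with what was taken out counted in, in percent of the substrate first charged, after cedar

**Main step.** Taken by itself, coupling turns each coupling partner into one target. At 0.950 equiv the coupling partner is the limiting reagent, so that charge is the ceiling. The violet readings instead level off at a mean of 24.5% from 6.00 min on. Plateau over charge gives 0.258: the capture share, target formed per coupling partner charged.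

**Decomposition added.** Coupling partner also turns into decomposed reagent, so two steps draw on it. Reading the rise as one exponential joins the two ends of the run: the violet reading at 1.00 min, held against the plateau, gives a loss constant of 0.846 min⁻¹, a half-life of 0.819 min. The time 20 min spans 24.4 of these, so hardly any coupling partner stands in the violet flask by then. Because that half-life is shorter than 20 min, this reckoning leaves waiting and heating little to couple and keeps cedar and maple at the plateau. The ochre run at 46 °C levels off at 20.0%, with a loss constant of 1.60 min⁻¹ and a capture share of 0.211, lower than the violet one.

**Remaining steps.** The radical scavenger takes hardly any of the radicals the initiator can supply. Target appears in the listed reactions as a product and nowhere as a reactant, so elm frees nothing. Larch adds 0.475 equiv of coupling partner, and at the full capture share this reckoning puts the violet flask at 36.8%. The initiator decomposes during those 20 min, and a dose meeting less of it may couple a smaller share, so that figure stands on the high side of this reckoning.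

The forecast gave 24.5% now, larch as best, 33% after larch and 24.8% after cedar: “Fresh partner should therefore give about half the original yield”.

**The result.** The violet flask holds 24.3% at 20 min. Option larch adds 7.1 percentage points and reaches 31.4%, while cedar stays at 24.3%.

    chain carrier + radical scavenger → ended chains B (k = 3.60 × 10⁸ M⁻¹ s⁻¹, Ea = 10.0 kJ mol⁻¹)
    coupling partner → decomposed reagent (k = 0.0120 s⁻¹, Ea = 92.0 kJ mol⁻¹)
    initiator → 2 initiating radical (k = 0.00140 s⁻¹, Ea = 90.0 kJ mol⁻¹)
    coupling partner + chain carrier → target + initiating radical (k = 64000 M⁻¹ s⁻¹, Ea = 19.0 kJ mol⁻¹)
    substrate + initiating radical → chain carrier (k = 80000 M⁻¹ s⁻¹, Ea = 27.0 kJ mol⁻¹)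
    2 chain carrier → ended chains A (k = 4.90 × 10⁸ M⁻¹ s⁻¹, Ea = 14.0 kJ mol⁻¹)
    (constants at 40 °C)

**Share carried.** On the larch dose the capture share comes to 0.150, lower than the 0.258 of the first charge; that dose met initiator at 18.6% of its charge. A neighbouring flask instead starts with 2.40 equiv of coupling partner and fresh initiator, other charges held. The violet capture share gives 61.9% target there, and that neighbour holds 61.3% at 20 min, with coupling partner at 0% and substrate at 37.6%.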